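**Strategy.** The ten-membered ring is closed across C3–C4. The target holds a tertiary carbinol (C4) three bonds from the ring alkene C1=C10 and 1,3 to the C6 oxygen: the retron of a diene–ketone homoallylation. The precursor is an open-chain trans-γ-lactone (C7/C8 set by conjugate addition to a chiral butenolide) carrying a β-hydroxy methyl ketone arm (C6–C5–C4) and a 2-substituted penta-2,4-dienyl arm (C9–C10=C1–C2=C3). Nickel-catalysed reductive cyclization joins the diene terminus C3 to the ketone carbon, delivers hydrogen to C2, leaves C1=C10 untouched and sets the C4 carbinol stereocentre through a zinc chelate with the C6 alkoxide. The α-methylene lactone travels as a silyloxymethyl group.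

Key step: step 10

Atom labels (germacrane numbering of the target): C1 ring =CH; C2, C3 ring CH2; C4 carbinol carbon with methyl C15; C5 CH2; C6 acyloxy CH; C7; C8 lactone O–CH; C9 CH2; C10 alkene carbon bearing C14H2OAc; C11; C12 lactone C=O; C13 exocyclic CH2.

Remark: compounds 1, 6, 10, 11 and 18 are taken as the commercial starting materials. TBS = tert-butyldimethylsilyl.

**Route**

Step 1
Reactants: 1 (S)-5-(hydroxymethyl)furan-2(5H)-one
Product: 2 (S)-5-(bromomethyl)furan-2(5H)-one
Conditions: CBr4, PPh3, CH2Cl2, 0 °C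
Reagents that add atoms: carbon tetrabromide BrC(Br)(Br)Br
Why: Appel reaction under neutral conditions converts the primary alcohol to the bromide without touching the base-sensitive butenolide or the C8 stereocentre.

Step 2
Reactants: 2 (S)-5-(bromomethyl)furan-2(5H)-one
Product: 4 (3R,4S,5S)-5-(bromomethyl)-4-ethenyl-3-(hydroxymethyl)oxolan-2-one, via bromomagnesium enolate 3 (not isolated)
Conditions: CH2=CHMgBr, CuBr·SMe2 (10 mol%), THF, −78 °C; then CH2O (gas), −78 → −40 °C; AcOH
Reagents that add atoms: vinylmagnesium bromide C=C[Mg]Br; formaldehyde C=O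
Why: Copper-catalysed conjugate addition to the butenolide should occur anti to the C8 bromomethyl group (sets C7), and aldol trapping of the enolate by formaldehyde anti to the new vinyl group installs C13 as a masked α-methylene group (C11 is destroyed later).

Step 3
Reactants: 4 (3R,4S,5S)-5-(bromomethyl)-4-ethenyl-3-(hydroxymethyl)oxolan-2-one
Product: 5 (3R,4S,5S)-5-(bromomethyl)-3-{[tert-butyl(dimethyl)silyl]oxymethyl}-4-ethenyloxolan-2-one
Conditions: TBSCl, imidazole, CH2Cl2, 0 → 25 °C
Reagents that add atoms: tert-butyldimethylsilyl chloride CC(C)(C)[Si](C)(C)Cl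
Why: Silylation of the primary alcohol blocks ether formation with the C9 bromide and keeps C13 as an inert β-silyloxy lactone until the last step.

Step 4
Reactants: 5 (3R,4S,5S)-5-(bromomethyl)-3-{[tert-butyl(dimethyl)silyl]oxymethyl}-4-ethenyloxolan-2-one; 6 but-3-en-2-one
Product: 7 (3R,4S,5S)-5-(bromomethyl)-3-{[tert-butyl(dimethyl)silyl]oxymethyl}-4-[(1E)-3-oxobut-1-en-1-yl]oxolan-2-one
Conditions: second-generation Hoveyda–Grubbs catalyst (5 mol%), 6 (4 equiv), CH2Cl2, 40 °C
Reagents that add atoms: none
Why: Olefin cross-metathesis of the only alkene in 5 with the electron-poor enone partner should give the E-enone and brings in C5, C4 and C15.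

Step 5
Reactants: 7 (3R,4S,5S)-5-(bromomethyl)-3-{[tert-butyl(dimethyl)silyl]oxymethyl}-4-[(1E)-3-oxobut-1-en-1-yl]oxolan-2-one
Product: 9 (3R,4R,5S)-5-(bromomethyl)-3-{[tert-butyl(dimethyl)silyl]oxymethyl}-4-[(1R)-1-hydroxy-3-oxobutyl]oxolan-2-one, via C6 pinacol boronate 8 (not isolated)
Conditions: B2pin2, CuCl (5 mol%), NaOt-Bu (8 mol%), (S)-1-[(R)-2-(diphenylphosphino)ferrocenyl]ethyldicyclohexylphosphine (6 mol%), MeOH (2 equiv), THF, 25 °C; then NaBO3·4H2O, THF/H2O, 25 °C
Reagents that add atoms: sodium perborate [Na+].[O-]OB=O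
Why: Copper-catalysed asymmetric conjugate borylation of the E-enone and stereoretentive oxidation of the C–B bond give the β-hydroxy ketone, the chiral bisphosphine controlling the face so that C6 is R (the ligand antipode is used instead if a test shows the opposite sense).

Step 6
Reactants: 10 prop-2-yn-1-ol; 11 bromoethene
Product: 12 pent-4-en-2-yn-1-ol
Conditions: PdCl2(PPh3)2 (2 mol%), CuI (4 mol%), i-Pr2NH, THF, 0 → 25 °C
Reagents that add atoms: none
Why: Sonogashira coupling joins C1 to C2 and gives the enynol that carries C14, C10, C1, C2 and C3.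

Step 7
Reactants: 12 pent-4-en-2-yn-1-ol
Product: 14 (2Z)-2-iodopenta-2,4-dien-1-ol, via dienylstannane 13 (not isolated)
Conditions: Bu3SnH, [(C5Me5)RuCl]4 (1.25 mol%), CH2Cl2, 25 °C; then I2, CH2Cl2, 0 °C
Reagents that add atoms: iodine II
Why: Hydroxyl-directed ruthenium-catalysed trans-hydrostannation should place tin on C10 and hydrogen on C1 anti to it, and iododestannylation with retention gives the iodide with iodine cis to the vinyl group.

Step 8
Reactants: 14 (2Z)-2-iodopenta-2,4-dien-1-ol
Product: 15 tert-butyl{[(2Z)-2-iodopenta-2,4-dien-1-yl]oxy}dimethylsilane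
Conditions: TBSCl, imidazole, CH2Cl2, 0 → 25 °C
Reagents that add atoms: tert-butyldimethylsilyl chloride CC(C)(C)[Si](C)(C)Cl
Why: Silylation gives an allylic ether at C14 that zerovalent nickel does not ionize, unlike the final acetate.

Step 9
Reactants: 9 (3R,4R,5S)-5-(bromomethyl)-3-{[tert-butyl(dimethyl)silyl]oxymethyl}-4-[(1R)-1-hydroxy-3-oxobutyl]oxolan-2-one; 15 tert-butyl{[(2Z)-2-iodopenta-2,4-dien-1-yl]oxy}dimethylsilane
Product: 16 diene ketone: lactone 9 in which the C9 bromide is replaced by the dienyl unit C10(CH2OTBS)=C1H–C2H=C3H2 (C9 cis to C2)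
Conditions: NiBr2·(MeOCH2CH2OMe) (10 mol%), 4,4'-di-tert-butyl-2,2'-bipyridine (10 mol%), NaI (0.5 equiv), Zn dust (2 equiv), 15 (1.5 equiv), DMA, 25 °C
Reagents that add atoms: none
Why: Nickel-catalysed reductive cross-electrophile coupling of the primary alkyl bromide with the alkenyl iodide forms C9–C10 with retention of the alkene geometry and tolerates the free hydroxyl, the ketone and the lactone.

Step 10
Reactants: 16 diene ketone
Product: 17 ten-membered carbocycle with C4 tertiary alcohol (4S) and C6 secondary alcohol (6R) trans-fused to the lactone and carrying C14-OTBS and C13-OTBS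
Conditions: Ni(acac)2 (20 mol%), Et2Zn (3.5 equiv), THF (0.005 M, slow addition of 16), 25 °C; aq. NH4Cl
Reagents that add atoms: none
Why: Proposed new method: zerovalent nickel (from Ni(acac)2 and Et2Zn) should couple the terminal C2=C3 alkene of the diene with the zinc-activated C4 ketone by oxidative cyclization to an oxanickelacycle whose allyl unit spans C2–C1–C10; ethyl transfer from zinc, β-hydride elimination (ethylene) and C–H reductive elimination at C2 then release the zinc alkoxide of 17 and zerovalent nickel. The closest known reaction is the nickel-catalysed homoallylation of aldehydes and ketones with 1,3-dienes promoted by Et3B or Et2Zn, known in cyclizing form for ω-dienyl aldehydes giving five- and six-membered rings; a ten-membered closure onto a ketone is not documented. The ten-membered carbocycle closes in the endo mode with respect to the C2=C3 alkene (both alkene carbons become ring atoms) and exo with respect to the carbonyl oxygen. The new C4 stereocentre should be set by the six-membered zinc chelate between the C6 alkoxide and the ketone oxygen, the diene arm attacking the face anti to C7 (1,3-anti relation of the C4 and C6 oxygens, as in the target), with the trans-lactone restricting the approach. The step needs regioselectivity (C3 over C10, secured because C10 is fully substituted; hydrogen to C2 and not C10, inherent to the five-membered nickelacycle), retention of the C1=C10 geometry (C10 is never σ-bound) and cyclization over oligomerization (high dilution, slow addition), while masking of the α-methylene group as CH2OTBS keeps nickel and Et2Zn away from the lactone. Translactonization to the C6 oxygen is disfavoured because it would give the cis-lactone.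

Step 11
Reactants: 18 (E)-but-2-enal
Product: 19 (Z)-2-iodobut-2-enal
Conditions: I2, K2CO3, DMAP (20 mol%), THF/H2O, 25 °C
Reagents that add atoms: iodine II
Why: α-Iodination of the enal by amine addition, iodination and elimination should give the Z-iodide (iodine cis to the methyl group).

Step 12
Reactants: 19 (Z)-2-iodobut-2-enal
Product: 20 (Z)-2-iodobut-2-en-1-ol
Conditions: NaBH4, CeCl3·7H2O, MeOH, 0 °C
Reagents that add atoms: none
Why: 1,2-Reduction of the enal gives the allylic alcohol without change of the alkene geometry.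

Step 13
Reactants: 20 (Z)-2-iodobut-2-en-1-ol
Product: 21 tert-butyl{[(2Z)-2-iodobut-2-en-1-yl]oxy}dimethylsilane
Conditions: TBSCl, imidazole, CH2Cl2, 0 → 25 °C
Reagents that add atoms: tert-butyldimethylsilyl chloride CC(C)(C)[Si](C)(C)Cl
Why: Silylation protects the hydroxyl for the lithiation and for the later esterification.

Step 14
Reactants: 21 tert-butyl{[(2Z)-2-iodobut-2-en-1-yl]oxy}dimethylsilane
Product: 23 (2Z)-2-{[tert-butyl(dimethyl)silyl]oxymethyl}but-2-enoic acid, via alkenyllithium 22 (not isolated)
Conditions: t-BuLi (2.1 equiv), Et2O, −78 °C; then CO2 (gas), −78 °C; 1 M HCl to pH 3 at 0 °C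
Reagents that add atoms: carbon dioxide O=C=O
Why: Iodine–lithium exchange and carboxylation proceed with retention at the alkenyl carbon, so the carboxyl group ends cis to the methyl group as in the side-chain ester of the target.

Step 15
Reactants: 17 ten-membered carbocycle; 23 (2Z)-2-{[tert-butyl(dimethyl)silyl]oxymethyl}but-2-enoic acid
Product: 25 C6 ester of 17 with acid 23, via mixed anhydride 24 (not isolated)
Conditions: 23, 2,4,6-Cl3C6H2COCl, Et3N, toluene, 25 °C; then 17, toluene, 80 °C (no DMAP)
Reagents that add atoms: none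
Why: Yamaguchi esterification acylates the secondary C6 hydroxyl while the tertiary C4 hydroxyl stays free, and omitting the nucleophilic catalyst avoids Z to E isomerization of the α-substituted crotonate.

Step 16
Reactants: 25 C6 ester
Product: 26 tetraol (free C14-OH and C13-OH and side-chain CH2OH beside the tertiary C4-OH)
Conditions: HF·pyridine, pyridine, THF, 0 → 25 °C
Reagents that add atoms: none
Why: Buffered fluoride cleaves the three primary silyl ethers and leaves the esters, the lactone and the tertiary alcohol untouched.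

Step 17
Reactants: 26 tetraol
Product: 28 target CNP0280960.1, via triacetate 27 (not isolated)
Conditions: Ac2O, pyridine, CH2Cl2, 0 → 25 °C; then DBU (1.2 equiv), 0 °C, short contact
Reagents that add atoms: acetic anhydride CC(=O)OC(C)=O
Why: The three primary alcohols are acetylated (the tertiary C4 hydroxyl is inert without a nucleophilic catalyst) and the β-acetoxy lactone then loses acetic acid by E1cB elimination to unveil the C11=C13 methylene group.

**Compound list**

1 | (S)-5-(hydroxymethyl)furan-2(5H)-one | O=C1C=C[C@@H](CO)O1 | starting material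
2 | (S)-5-(bromomethyl)furan-2(5H)-one | O=C1C=C[C@@H](CBr)O1 | intermediate
3 | bromomagnesium enolate of the 4,5-trans 5-(bromomethyl)-4-ethenyl lactone | Br[Mg]OC1=C[C@H](C=C)[C@@H](CBr)O1 | intermediate
4 | (3R,4S,5S)-5-(bromomethyl)-4-ethenyl-3-(hydroxymethyl)oxolan-2-one (3,4-trans, 4,5-trans) | O=C1O[C@H](CBr)[C@@H](C=C)[C@@H]1CO | intermediate
5 | (3R,4S,5S)-5-(bromomethyl)-3-{[tert-butyl(dimethyl)silyl]oxymethyl}-4-ethenyloxolan-2-one | O=C1O[C@H](CBr)[C@@H](C=C)[C@@H]1CO[Si](C)(C)C(C)(C)C | intermediate
6 | but-3-en-2-one (methyl vinyl ketone) | C=CC(C)=O | starting material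
7 | (3R,4S,5S)-5-(bromomethyl)-3-{[tert-butyl(dimethyl)silyl]oxymethyl}-4-[(1E)-3-oxobut-1-en-1-yl]oxolan-2-one | O=C1O[C@H](CBr)[C@@H](/C=C/C(C)=O)[C@@H]1CO[Si](C)(C)C(C)(C)C | intermediate
8 | C6 pinacol boronate (boron in the place of the C6 hydroxyl of 9, same spatial arrangement) | O=C1O[C@H](CBr)[C@@H]([C@H](B2OC(C)(C)C(C)(C)O2)CC(C)=O)[C@@H]1CO[Si](C)(C)C(C)(C)C | intermediate
9 | (3R,4R,5S)-5-(bromomethyl)-3-{[tert-butyl(dimethyl)silyl]oxymethyl}-4-[(1R)-1-hydroxy-3-oxobutyl]oxolan-2-one | O=C1O[C@H](CBr)[C@@H]([C@H](O)CC(C)=O)[C@@H]1CO[Si](C)(C)C(C)(C)C | intermediate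
10 | prop-2-yn-1-ol | C#CCO | starting material
11 | bromoethene (vinyl bromide) | C=CBr | starting material
12 | pent-4-en-2-yn-1-ol | C=CC#CCO | intermediate
13 | (2Z)-2-(tributylstannyl)penta-2,4-dien-1-ol | C=C/C=C(\[Sn](CCCC)(CCCC)CCCC)CO | intermediate
14 | (2Z)-2-iodopenta-2,4-dien-1-ol | C=C/C=C(\I)CO | intermediate
15 | tert-butyl{[(2Z)-2-iodopenta-2,4-dien-1-yl]oxy}dimethylsilane | C=C/C=C(\I)CO[Si](C)(C)C(C)(C)C | intermediate
16 | diene ketone: trans,trans-lactone with C8 bearing the (2E)-2-(silyloxymethyl)penta-2,4-dienyl arm (C9 cis to C2), C7 bearing the (1R)-1-hydroxy-3-oxobutyl arm, C11 bearing CH2OTBS | O=C1O[C@H](C/C(CO[Si](C)(C)C(C)(C)C)=C\C=C)[C@@H]([C@H](O)CC(C)=O)[C@@H]1CO[Si](C)(C)C(C)(C)C | intermediate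
17 | ten-membered carbocycle: C4 tertiary alcohol (4S), free C6 hydroxyl (6R), C1=C10 alkene with C14-OTBS, trans-fused lactone with C11 bearing H and CH2OTBS | O=C1O[C@@H]2C/C(CO[Si](C)(C)C(C)(C)C)=C\CC[C@](C)(O)C[C@@H](O)[C@H]2[C@@H]1CO[Si](C)(C)C(C)(C)C | intermediate
18 | (E)-but-2-enal (crotonaldehyde) | C/C=C/C=O | starting material
19 | (Z)-2-iodobut-2-enal | C/C=C(\I)C=O | intermediate
20 | (Z)-2-iodobut-2-en-1-ol | C/C=C(\I)CO | intermediate
21 | tert-butyl{[(2Z)-2-iodobut-2-en-1-yl]oxy}dimethylsilane | C/C=C(\I)CO[Si](C)(C)C(C)(C)C | intermediate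
22 | (Z)-alkenyllithium from 21 (lithium cis to methyl) | C/C=C(\[Li])CO[Si](C)(C)C(C)(C)C | intermediate
23 | (2Z)-2-{[tert-butyl(dimethyl)silyl]oxymethyl}but-2-enoic acid | C/C=C(\C(=O)O)CO[Si](C)(C)C(C)(C)C | intermediate
24 | mixed anhydride of 23 with 2,4,6-trichlorobenzoic acid | C/C=C(\C(=O)OC(=O)c1c(Cl)cc(Cl)cc1Cl)CO[Si](C)(C)C(C)(C)C | intermediate
25 | C6 ester of 17 with acid 23 (three TBS ethers, free C4-OH) | O=C1O[C@@H]2C/C(CO[Si](C)(C)C(C)(C)C)=C\CC[C@](C)(O)C[C@@H](OC(=O)/C(=C\C)CO[Si](C)(C)C(C)(C)C)[C@H]2[C@@H]1CO[Si](C)(C)C(C)(C)C | intermediate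
26 | tetraol: 25 with the three silyl ethers cleaved | O=C1O[C@@H]2C/C(CO)=C\CC[C@](C)(O)C[C@@H](OC(=O)/C(=C\C)CO)[C@H]2[C@@H]1CO | intermediate
27 | triacetate: C14-OAc, side-chain CH2OAc and C13-OAc | O=C1O[C@@H]2C/C(COC(C)=O)=C\CC[C@](C)(O)C[C@@H](OC(=O)/C(=C\C)COC(C)=O)[C@H]2[C@@H]1COC(C)=O | intermediate
28 | CNP0280960.1 | C=C1C(=O)O[C@@H]2C/C(COC(C)=O)=C\CC[C@](C)(O)C[C@@H](OC(=O)/C(=C\C)COC(C)=O)[C@@H]12 | target

**Totals**

Total step count: 17. Longest linear sequence: 10 steps (steps 1–5, 9, 10, 15, 16, 17).

**Steps most likely to fail**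

1. Step 10 (Proposed new method). The nickelacycle may not form on the hindered, chelated methyl ketone, so that diene oligomerization, ethyl transfer to the ketone or retro-aldol cleavage of the zinc aldolate takes over. The fallback closes the same bond by a samarium Barbier reaction, using known chemistry. From 15, hydroboration of the terminal vinyl group (9-BBN, THF; NaBO3·4H2O) gives (3Z)-5-{[tert-butyl(dimethyl)silyl]oxy}-4-iodopent-3-en-1-ol F1. Coupling of F1 with 9 under the conditions of step 9 gives the C3 primary alcohol F2. I2, PPh3 and imidazole at 0 °C convert the primary hydroxyl into the C3 iodide F3. TESOTf and 2,6-lutidine give the C6 triethylsilyl ether F4. SmI2 with HMPA in THF at high dilution reduces the iodide and adds the alkylsamarium to the C4 ketone, giving the macrocyclic C6 silyl ether F5. PPTS in MeOH removes the triethylsilyl group and the route is rejoined at 17.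

2. Step 9. Reduction or β-elimination at C9 (loss of bromide with opening of the lactone) and homocoupling of the dienyl iodide may outrun the cross-coupling. The fallback replaces the radical cross-electrophile manifold by a Negishi coupling with a preformed nucleophile. From 15, iodine–lithium exchange (t-BuLi, Et2O, −78 °C) and ZnBr2 give the (Z)-dienylzinc bromide F6. Coupling of F6 (2.5 equiv) with 9, catalysed by [1,3-bis(2,6-diisopropylphenyl)imidazol-2-ylidene](3-chloropyridyl)palladium dichloride with LiBr in THF/NMP at 25 °C, should give 16, where the route is rejoined.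

3. Step 5. Facial selectivity of the boryl–copper addition may be poor if the C7 stereocentre opposes the ligand, and the catalytic alkoxide may induce elimination across C7–C8. The fallback builds the same arm by an aldol reaction and bypasses steps 4 and 5. From 5, ozonolysis (O3, CH2Cl2/MeOH, −78 °C; Me2S) gives the C6 aldehyde F7. An L-proline-catalysed aldol reaction with acetone (acetone/DMSO, 25 °C) should give 9 directly, the catalyst setting 6R in the sense established for α-branched aldehydes.

**Further compounds**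

F1 | step 10 | (3Z)-5-{[tert-butyl(dimethyl)silyl]oxy}-4-iodopent-3-en-1-ol | OCC/C=C(\I)CO[Si](C)(C)C(C)(C)C
F2 | step 10 | C3 primary alcohol: 16 with C2H2–C3H2OH in the place of the C2=C3 vinyl group | O=C1O[C@H](C/C(CO[Si](C)(C)C(C)(C)C)=C\CCO)[C@@H]([C@H](O)CC(C)=O)[C@@H]1CO[Si](C)(C)C(C)(C)C
F3 | step 10 | C3 iodide of F2 | O=C1O[C@H](C/C(CO[Si](C)(C)C(C)(C)C)=C\CCI)[C@@H]([C@H](O)CC(C)=O)[C@@H]1CO[Si](C)(C)C(C)(C)C
F4 | step 10 | C6 triethylsilyl ether of F3 | O=C1O[C@H](C/C(CO[Si](C)(C)C(C)(C)C)=C\CCI)[C@@H]([C@H](O[Si](CC)(CC)CC)CC(C)=O)[C@@H]1CO[Si](C)(C)C(C)(C)C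
F5 | step 10 | C6 triethylsilyl ether of macrocycle 17 | O=C1O[C@@H]2C/C(CO[Si](C)(C)C(C)(C)C)=C\CC[C@](C)(O)C[C@@H](O[Si](CC)(CC)CC)[C@H]2[C@@H]1CO[Si](C)(C)C(C)(C)C
F6 | step 9 | (Z)-dienylzinc bromide from 15 (zinc cis to the vinyl group) | C=C/C=C(\[Zn]Br)CO[Si](C)(C)C(C)(C)C
F7 | step 5 | 5-(bromomethyl)-3-{[tert-butyl(dimethyl)silyl]oxymethyl}-2-oxooxolane-4-carbaldehyde (3,4-trans, 4,5-trans) | O=C1O[C@H](CBr)[C@@H](C=O)[C@@H]1CO[Si](C)(C)C(C)(C)C
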